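**Retrosynthetic overview**
1. Target ⇒ 10-bromo-β-chamigrene: the cis C-2 Br / C-3 Cl pair cannot come from anti addition, so it is first written as a ring-A epoxide (two C–O bonds); chloride then opens C-3 and bromide inverts C-2.
2. 10-Bromo-β-chamigrene ⇒ spiro ketone (C=O to C=CH2) ⇒ Diels–Alder of isoprene onto (R)-4-bromo-3,3-dimethyl-2-methylidenecyclohexanone; ring A and spiro C-6 are made here, steered by C-10.
3. Bromo enone ⇒ 2-phosphonocyclohexanone (HWE with CH2O) ⇒ acyclic (S)-epoxy β-ketophosphonate, by a new invertive epoxide-to-bromonium cyclisation that closes ring B and turns the C-10–O stereocentre into C-10–Br.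
4. Epoxide ⇒ Shi epoxidation of the prenylated β-ketophosphonate ⇒ dimethyl (2-oxopropyl)phosphonate + prenyl bromide.
5. Ring order: ring B first, ring A (spiro) second; all four stereocentres descend from two epoxidations whose oxygen atoms are later excised.

Assumption: positions are cited in chamigrene numbering (C-1 to C-5 ring A, C-6 spiro carbon, C-7 to C-11 ring B) for all intermediates; the L-fructose-derived Shi ketone is taken as a purchasable catalyst.

**Route**

Step 1
Reactants: 1 dimethyl (2-oxopropyl)phosphonate; 2 1-bromo-3-methylbut-2-ene (prenyl bromide)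
Product: 3 dimethyl (6-methyl-2-oxohept-5-en-1-yl)phosphonate
Conditions: NaH, THF, 0 °C; n-BuLi, 0 °C; then 2, 0 °C → rt; 1 M aq. HCl
Reagents that add atoms: none
Why: Dianion alkylation of a β-ketophosphonate: the terminal (γ) carbanion, the more basic site, is alkylated by the allylic bromide by SN2 substitution, and no stereocentre is formed.

Step 2
Reactants: 3 dimethyl (6-methyl-2-oxohept-5-en-1-yl)phosphonate
Product: 4 dimethyl {4-[(2S)-3,3-dimethyloxiran-2-yl]-2-oxobutyl}phosphonate
Conditions: 1,2:4,5-di-O-isopropylidene-β-L-erythro-2,3-hexodiulo-2,6-pyranose (L-fructose-derived Shi ketone, 30 mol %), KHSO5 (as 2KHSO5·KHSO4·K2SO4), K2CO3, Bu4NHSO4 (5 mol %), MeCN/CH2(OMe)2/aq. Na2B4O7 buffer, pH 10.5, 0 °C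
Reagents that add atoms: potassium peroxymonosulfate, [K+].[O-]S(=O)(=O)OO
Why: Shi asymmetric epoxidation: the chiral dioxirane transfers oxygen through the spiro transition state to one face of the trisubstituted alkene, and the L-fructose-derived catalyst gives the (S)-epoxide, whose C-10–O bond is the stereochemical source of (R)-C-10–Br after the inversion in step 3.

Step 3
Reactants: 4 dimethyl {4-[(2S)-3,3-dimethyloxiran-2-yl]-2-oxobutyl}phosphonate
Product: 6 dimethyl [(3R)-3-bromo-2,2-dimethyl-6-oxocyclohexyl]phosphonate (both C-1 epimers), via bromohydrin silyl ether 5 (not isolated)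
Conditions: Me3SiBr (1.05 equiv), CH2Cl2, −78 °C; then (CF3)2CHOH, TfOH (20 mol %), −40 → 0 °C
Reagents that add atoms: bromotrimethylsilane, C[Si](C)(C)Br
Why: Proposed new method: an invertive epoxide-to-bromonium relay cyclisation in which Me3SiBr opens the epoxide anti to give 5, then in (CF3)2CHOH with catalytic TfOH the freed C-10 oxygen adds to the C-7 ketone and leaves as the neutral ketone from the cyclic oxocarbenium ion with anchimeric assistance by the neighbouring bromine, so the bromonium ion forms on the face opposite the former epoxide oxygen (C–O replaced by C–Br with inversion, whichever carbon bromide attacked first), and the phosphonate-stabilised enol carbon then closes the six-membered ring at the tertiary terminus anti to bromine to give (R)-C-10; the closest known reaction types are enantiospecific solvolytic bromonium generation from enantioenriched bromohydrins or vicinal bromochlorides in polyene cyclisations and the acid-mediated O-to-C isomerisation of cyclic enol ethers of 1,3-dicarbonyl compounds.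

Step 4
Reactants: 6 dimethyl [(3R)-3-bromo-2,2-dimethyl-6-oxocyclohexyl]phosphonate
Product: 7 (4R)-4-bromo-3,3-dimethyl-2-methylidenecyclohexan-1-one
Conditions: 37% aq. CH2O, K2CO3, THF/H2O, 0 °C → rt
Reagents that add atoms: formaldehyde, C=O
Why: Horner–Wadsworth–Emmons methylenation of the α-substituted β-ketophosphonate with formaldehyde under mild carbonate conditions; both C–P epimers converge and C-10 is not touched.

Step 5
Reactants: 7 (4R)-4-bromo-3,3-dimethyl-2-methylidenecyclohexan-1-one; 8 isoprene (2-methylbuta-1,3-diene)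
Product: 9 (4R,6S)-4-bromo-5,5,9-trimethylspiro[5.5]undec-8-en-1-one
Conditions: Me2AlCl (0.3 equiv), CH2Cl2, −40 → −20 °C
Reagents that add atoms: none
Why: Lewis-acid-catalysed Diels–Alder reaction with "para" regiochemistry, in which the diene adds to the face of the exocyclic enone anti to the pseudo-axial C-11 methyl of the conformer with equatorial bromine, so the new C-6–C-1 bond is axial and trans to Br and the spiro centre C-6 is set by C-10.

Step 6
Reactants: 9 (4R,6S)-4-bromo-5,5,9-trimethylspiro[5.5]undec-8-en-1-one
Product: 10 (6R,10R)-10-bromo-3,11,11-trimethyl-7-methylidenespiro[5.5]undec-2-ene (10-bromo-β-chamigrene)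
Conditions: Cp2TiMe2 (3 equiv), PhMe/THF, 65 °C, dark
Reagents that add atoms: dimethyltitanocene, C[Ti](C)(C1C=CC=C1)C1C=CC=C1
Why: Petasis methylenation through Cp2Ti=CH2 is non-basic and works on hindered ketones, so the secondary bromide and the ring-A alkene survive and no stereocentre changes.

Step 7
Reactants: 10 (6R,10R)-10-bromo-3,11,11-trimethyl-7-methylidenespiro[5.5]undec-2-ene
Product: 11 (2R,3S,6R,10R)-10-bromo-2,3-epoxy-3,11,11-trimethyl-7-methylidenespiro[5.5]undecane
Conditions: dimethyldioxirane (1.1 equiv, acetone solution), CH2Cl2, −40 → −20 °C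
Reagents that add atoms: dimethyldioxirane, CC1(C)OO1
Why: Dioxirane epoxidation (concerted oxygen transfer) picks the trisubstituted ring-A alkene over the hindered 1,1-disubstituted exocyclic one and attacks the face anti to the axial C-7 of the ring-A half-chair (the bulky CMe2 carbon C-11 sits equatorial), which fixes both C–O bonds at C-2 and C-3 syn to C-11.

Step 8
Reactants: 11 (2R,3S,6R,10R)-10-bromo-2,3-epoxy-3,11,11-trimethyl-7-methylidenespiro[5.5]undecane
Product: 12 (2R,3R,6R,10R)-10-bromo-3-chloro-3,11,11-trimethyl-7-methylidenespiro[5.5]undecan-2-ol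
Conditions: HCl (1.0 M in Et2O, 1.2 equiv), CH2Cl2, −40 °C
Reagents that add atoms: hydrogen chloride, Cl
Why: Acid-mediated anti ring opening of a trisubstituted epoxide at the tertiary carbon (Markovnikov, borderline SN2) puts chloride on C-3 with inversion, on the C-7 face, and leaves the C-2 hydroxyl on the original oxygen face.

Step 9
Reactants: 12 (2R,3R,6R,10R)-10-bromo-3-chloro-3,11,11-trimethyl-7-methylidenespiro[5.5]undecan-2-ol
Product: 14 (2S,3R,6R,10R)-2,10-dibromo-3-chloro-3,11,11-trimethyl-7-methylidenespiro[5.5]undecane (target), via triflate 13 (not isolated)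
Conditions: Tf2O, pyridine, CH2Cl2, −30 → 0 °C; then n-Bu4NBr, PhMe, 40 °C
Reagents that add atoms: trifluoromethanesulfonic anhydride (atoms kept only in 13), O=S(=O)(OS(=O)(=O)C(F)(F)F)C(F)(F)F; tetrabutylammonium bromide, CCCC[N+](CCCC)(CCCC)CCCC.[Br-]
Why: SN2 displacement of the secondary triflate by bromide with inversion places Br at C-2 cis to Cl (C-2 becomes S); in the diequatorial chair the triflate has no anti-periplanar hydrogen or chlorine, so elimination and chloronium participation are disfavoured.

**Compound list**
1 | dimethyl (2-oxopropyl)phosphonate | CC(=O)CP(=O)(OC)OC | starting material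
2 | 1-bromo-3-methylbut-2-ene (prenyl bromide) | CC(C)=CCBr | starting material
3 | dimethyl (6-methyl-2-oxohept-5-en-1-yl)phosphonate | CC(C)=CCCC(=O)CP(=O)(OC)OC | intermediate
4 | dimethyl {4-[(2S)-3,3-dimethyloxiran-2-yl]-2-oxobutyl}phosphonate | COP(=O)(OC)CC(=O)CC[C@@H]1OC1(C)C | intermediate
5 | dimethyl {(5S)-6-bromo-6-methyl-2-oxo-5-[(trimethylsilyl)oxy]heptyl}phosphonate (expected major regioisomer, not isolated) | COP(=O)(OC)CC(=O)CC[C@H](O[Si](C)(C)C)C(C)(C)Br | intermediate
6 | dimethyl [(3R)-3-bromo-2,2-dimethyl-6-oxocyclohexyl]phosphonate (both C-1 epimers) | COP(=O)(OC)C1C(=O)CC[C@@H](Br)C1(C)C | intermediate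
7 | (4R)-4-bromo-3,3-dimethyl-2-methylidenecyclohexan-1-one | C=C1C(=O)CC[C@@H](Br)C1(C)C | intermediate
8 | isoprene (2-methylbuta-1,3-diene) | C=CC(C)=C | starting material
9 | (4R,6S)-4-bromo-5,5,9-trimethylspiro[5.5]undec-8-en-1-one | O=C1CC[C@@H](Br)C(C)(C)[C@@]12CCC(C)=CC2 | intermediate
10 | (6R,10R)-10-bromo-3,11,11-trimethyl-7-methylidenespiro[5.5]undec-2-ene (10-bromo-β-chamigrene) | C=C1CC[C@@H](Br)C(C)(C)[C@@]12CCC(C)=CC2 | intermediate
11 | (2R,3S,6R,10R)-10-bromo-2,3-epoxy-3,11,11-trimethyl-7-methylidenespiro[5.5]undecane (oxygen syn to C-11) | C=C1CC[C@@H](Br)C(C)(C)[C@@]12CC[C@]3(C)O[C@@H]3C2 | intermediate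
12 | (2R,3R,6R,10R)-10-bromo-3-chloro-3,11,11-trimethyl-7-methylidenespiro[5.5]undecan-2-ol | C=C1CC[C@@H](Br)C(C)(C)[C@@]12CC[C@@](C)(Cl)[C@H](O)C2 | intermediate
13 | (2R,3R,6R,10R)-10-bromo-3-chloro-3,11,11-trimethyl-7-methylidenespiro[5.5]undecan-2-yl trifluoromethanesulfonate (not isolated) | C=C1CC[C@@H](Br)C(C)(C)[C@@]12CC[C@@](C)(Cl)[C@H](OS(=O)(=O)C(F)(F)F)C2 | intermediate
14 | (2S,3R,6R,10R)-2,10-dibromo-3-chloro-3,11,11-trimethyl-7-methylidenespiro[5.5]undecane | C=C1CC[C@@H](Br)C(C)(C)[C@@]12CC[C@@](C)(Cl)[C@@H](Br)C2 | target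

**Step count and risks**
Total steps: 9. Longest linear sequence: 9 (the route is fully linear).

The three steps most likely to fail:

Step 3 (the proposed new step). The danger is that the bromohydrin returns to the epoxonium ion and cyclises with oxygen retained (a 4-hydroxy ring), or stops at an O-cyclised enol ether, or that ionisation at the secondary carbon is too slow. The fallback uses only established reaction types and moves the ionisation to a tertiary carbinol. It sets out from 4: soft-bromide SN2 opening at the less substituted epoxide carbon with Li2NiBr4 (THF, 0 °C → rt) gives, with inversion at C-10, the tertiary bromohydrin dimethyl [(5R)-5-bromo-6-hydroxy-6-methyl-2-oxoheptyl]phosphonate F1, which is isolated. Ionising the tertiary alcohol with BF3·OEt2 in CH2Cl2/(CF3)2CHOH at −20 °C (acid-promoted enantiospecific bromonium formation from a tertiary bromohydrin, with intramolecular capture by the enol carbon) then closes ring B. The fallback comes back to the route at 6.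

Step 7. The face selectivity rests on a conformational argument (C-7 axial on ring A, attack anti to it); if the oxidant instead prefers the C-7 face, the wrong epoxide forms. The fallback turns that same preference around by a halohydrin detour. It sets out from 10: NBS in acetone/H2O at 0 °C gives (2S,3S,6R,10R)-2,10-dibromo-3,11,11-trimethyl-7-methylidenespiro[5.5]undecan-3-ol F2 (Br+ on the face the electrophile prefers, water anti at the tertiary carbon). K2CO3 in MeOH closes it by backside attack at C-2, which puts the oxygen on the opposite face. The fallback comes back to the route at 11.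

Step 9. Bromide must enter C-2 axially, 1,3-syn to C-7, so the displacement may be slow and give ring contraction or elimination instead. The fallback drops the oxygen relay for a selenium relay with a neutral, softer leaving group. It sets out from 10: PhSeCl (CH2Cl2, −78 °C → rt, thermodynamic Markovnikov anti adduct) gives (2R,3R,6R,10R)-10-bromo-3-chloro-3,11,11-trimethyl-7-methylidene-2-(phenylselanyl)spiro[5.5]undecane F3. MeOTf (CH2Cl2, 0 °C) converts it into methyl(phenyl)[(2R,3R,6R,10R)-10-bromo-3-chloro-3,11,11-trimethyl-7-methylidenespiro[5.5]undecan-2-yl]selenonium trifluoromethanesulfonate F4, and n-Bu4NBr (MeCN, 40 °C) displaces the selenide with inversion. The fallback comes back to the route at 14.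

**Further compounds**
F1 | step 3 | dimethyl [(5R)-5-bromo-6-hydroxy-6-methyl-2-oxoheptyl]phosphonate | COP(=O)(OC)CC(=O)CC[C@@H](Br)C(C)(C)O
F2 | step 7 | (2S,3S,6R,10R)-2,10-dibromo-3,11,11-trimethyl-7-methylidenespiro[5.5]undecan-3-ol | C=C1CC[C@@H](Br)C(C)(C)[C@@]12CC[C@](C)(O)[C@@H](Br)C2
F3 | step 9 | (2R,3R,6R,10R)-10-bromo-3-chloro-3,11,11-trimethyl-7-methylidene-2-(phenylselanyl)spiro[5.5]undecane | C=C1CC[C@@H](Br)C(C)(C)[C@@]12CC[C@@](C)(Cl)[C@H]([Se]c1ccccc1)C2
F4 | step 9 | methyl(phenyl)[(2R,3R,6R,10R)-10-bromo-3-chloro-3,11,11-trimethyl-7-methylidenespiro[5.5]undecan-2-yl]selenonium trifluoromethanesulfonate | C=C1CC[C@@H](Br)C(C)(C)[C@@]12CC[C@@](C)(Cl)[C@H]([Se+](C)c1ccccc1)C2.[O-]S(=O)(=O)C(F)(F)F
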